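Target and starting material cannot stand together in these flasks without forming side product, and each recipe sets how long they do.

in all of them: enzyme 0.050 µM; time 30 s
- Saturday's: starting material 0.50 mM; second substrate 0.550 mM; everything together at the start
- Sunday's: starting material 0.50 mM; second substrate 0.550 mM (in portions, 4, over 20 s); first portion at the start, last at 20 s
- Wednesday's: starting material 0.50 mM; second substrate 0.550 mM (fed, over 20 s); all else is in the flask from the start; the feed brings no volume worth counting
- Friday's: starting material 0.50 mM (fed, over 20 s); second substrate 0.550 mM; all else is in the flask from the start; the feed brings no volume worth counting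

    second substrate + starting complex ⇌ ternary complex (K1 = 3900 M⁻¹, k1 = 1.3 × 10⁷ M⁻¹ s⁻¹)
    starting material + enzyme ⇌ starting complex (K2 = 91000 M⁻¹, k2 = 2.3 × 10⁸ M⁻¹ s⁻¹)
    starting material + target → side product (k3 = 230 M⁻¹ s⁻¹)
    ternary complex → enzyme + target (k4 = 4000 s⁻¹)

1. which flask leads in amount of target, in percent of the starting material charged ("all alike" within 1.5 percentage points) (Saturday's / Sunday's / Wednesday's / Friday's / all alike)
2. how much target is there at the end, in percent of the starting material charged: Saturday's
3. how much target is there at the end, in percent of the starting material charged: Sunday's
4. how much target is there at the end, in percent of the starting material charged: Wednesday's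
5. how much target is there at the end, in percent of the starting material charged: Friday's

- percent here means starting material units held: one side product counts as two
- run time (Saturday's): 30 s

Take Saturday's first, with S, T and B for the concentrations of starting material, target and second substrate, and climb from the fastest rung. Enzyme meets starting material within 6.03 × 10⁻⁶ s. With binding constant times S at 46 at the start, enzyme is held as starting complex and ternary complex while S stands high. A share 0.545 of ternary complex goes on to target, the rest back. Take κ as the forward constant times that share times the enzyme, and M as the Michaelis constant, the two ways out of ternary complex over the forward constant. B then falls at κ·B/(1 + B/M):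

κ = 0.355 s⁻¹, M = 0.564 mM

Ternary complex lives 1.36 × 10⁻⁴ s, far shorter than 1/κ, so it keeps pace with B and stands to starting complex as B to M. M lies close to the charged B, so B falls first-order only well below M. Target's half-life against S as charged, 6.0 s, is shorter than the 30 s run.

Carry the rival number ρ, the side-step constant over κ, 0.649 mM⁻¹. Side product per turnover is ρ·S·T·(1/B + 1/M), a selectivity ratio. It vanishes at both ends: T is zero at the start, S at the finish. To join the ends, ignore the side step's own draw and write S = B − d and T = b − B, where b is the starting B and d is b minus the charged S. With B as the clock:

side product = ρ·(0.5·(b·b − d·d) − b·d·ln(b/d) + (b − d)·(b − d)·(b − d)/(6·M))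

But each side product takes one S and one T, which narrows the span b − d that they share. The sum goes roughly with the cube of that span, so I divide it by 1 + 3·x, with x the undivided side product over the charged S.

Saturday's: d = 0.0500 mM, undivided 0.0785 mM, side product 0.0534 mM, target 78.7%

I expect Sunday's and Wednesday's lower, because their B is smaller: portions of 0.138 mM, and a feed that holds B near 0.0899 mM. I expect Friday's higher, because its feed of 0.0250 mM s⁻¹ is slower than the enzyme's 0.0987 mM s⁻¹ at charged B, which keeps S low.

The forecast named Friday's, with 77%, 63%, 63% and 90% in flask order: “Feeding the starting material keeps it scarce and protects the target”.

The flasks give 78.0%, 57.0%, 61.8% and 94.3%, so Friday's leads.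

Saturday's has come to rest. Its starting material, the limiting reagent, stands at 0% after 30.0 s, so ρ·S·T·(1/B + 1/M) is zero there, and 19.1% of the second substrate remains unused. At 300 s its target still reads 78.0%, as it already did at 15.0 s. Sunday's reads 57.0% and Friday's 94.3% at 300 s, so more time changes neither.

Now Sunday's recipe with 0.12 mM of starting material. Its first portion outweighs the charge, d = 0.0175 mM, and by the rate law above B reaches d in 6.41 s, sooner than the next portion at 6.67 s. So ρ gives 0.00315 mM undivided, 0.00292 mM side product and 95.1% target. The flask gives 94.0% target and 6.02% side product.

(The numbers were drawn at random within sensible limits; the result is computed.)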